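The runs come from a simulation from invented constants, noise included.

The ratio of Z squared to time, with Z as a fraction of the X charged, is the number we carry; we call it the slope S.

the same everywhere: X 0.066 M; D 13 mM
- amber: Q 1.2 equiv; G 5 mol%; the very flask that is asked about, followed so far
- green: Q 1.2 equiv; G 10 mol%; run made earlier
- flask: Q 1.20 equiv; G 5 mol%; volume of the second phase over the first 2.0

- amber (time / min: Z / %, X / %): 2.00: 1, 99; 4.00: 1, 97; 6.00: 4, 93; 8.00: 8, 93; 10.0: 10, 93
- green (time / min: Z / %, X / %): 3.00: 3, 94; 8.00: 11, 90; 15.0: 18, 81; 25.0: 22, 77; 30.0: 25, 76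

(standard deviation of a reading: 1.5 percentage points)

* factor on the rate of making Z when 5.0% of the X are converted if Q is charged twice over
* factor on the rate when 5.0% of the X are converted if G is charged at 1 mol% instead

- in the second phase: Q, J; everything else is in the first
- charges count per volume of the first phase; a concentration in a rate is the amount of a species over the volume of its own phase; every rate counts per litre of the first phase
- steps that have been proposed: G + Q <-> E + J; X + E <-> Z + G; D + E <-> L
- the earlier runs hold the two phases in the same ratio of volumes as the flask asked about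
- no earlier run changes the charge of Q; that part of a forecast is a guess

In the green run S reads 0.00216 min⁻¹ at 15.0 min and 0.00208 min⁻¹ at 30.0 min. So Z there grows roughly as the root of time, and a steady S means that Z rises at S/(2Z). The earliest readings lie below that line, so this is a rough rule at low conversion.

In the amber run the last reading gives 0.00100 min⁻¹ at 10.0 min, and this is the slope S we carry, but it rests on one reading of 10% with a scatter of 1.5 percentage points. Amber over green, S reads 0.481 and the loading of G is 0.500, so we take S as proportional to the loading. Our own reckoning for 1 mol% of G is then a factor of 0.200. No run changes Q, so we offer no figure for it.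

The forecast gives 1.7 for doubled Q and 0.28 for less G, reading the runs as “inhibition by the co-product J through a reversible first step”. On G it stands higher than ours.

    G + Q ⇌ E + J (K = 0.270, k = 0.150 L mol⁻¹ s⁻¹)
    X + E ⇌ Z + G (K = 0.540, k = 0.500 L mol⁻¹ s⁻¹)
    D + E ⇌ L, settled at all times (K = 110 L mol⁻¹)

The flask gives 1.70 for doubled Q and 0.212 for 1 mol% of G, and at 5.0% conversion, reached after 5.68 min, the amber flask makes Z at 6.04 × 10⁻⁴ M min⁻¹. For that amber flask, [X] as charged times S/(2Z) gives 6.60 × 10⁻⁴ M min⁻¹. Scaled to 1 mol% of G, S becomes 2.00 × 10⁻⁴ min⁻¹, which gives 1.32 × 10⁻⁴ M min⁻¹, and the flask at that loading makes Z at 1.28 × 10⁻⁴ M min⁻¹.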